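# Proposed total synthesis of ebenfuran IV (24) by aryne/iodonium ylide annulation

## Structural features

The target 24 is a 2-arylbenzofuran. Ring A (the benzo ring, C3a to C7a) is fused to a furan (O1, C2, C3), and C2 carries ring B, a 4-hydroxy-2-methoxyphenyl group, through the C2–C1' bond. The furan is fully substituted, with a formyl group on C3. Ring A is pentasubstituted: OH on C4, a prenyl (3-methylbut-2-enyl) chain on C5, OMe on C6, and only C7 bears hydrogen. There is no stereocentre and no stereogenic double bond, so no stereocentres stand next to each other and the problem is purely one of regiochemistry and functional-group tolerance. The fragile parts are the trisubstituted prenyl olefin (acids, electrophiles, and cyclisation onto the neighbouring C4 phenol to a chroman), the electron-rich aldehyde and the two free phenols. The real difficulty is the crowded, contiguous array C3–C3a–C4–C5–C6 and the need to tell the C4 oxygen (free OH) from the C6 oxygen (OMe). The key step uses the fact that O1 and C3 sit on the adjacent ring A carbons C7a and C3a, and that C3a is flanked by the C4 oxygen. An aryne spanning C3a–C7a is therefore polarised to accept an oxygen nucleophile at C7a and to carry its carbanion at C3a, and the symmetric phenol from which it is made can give only this one aryne.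

## Logic of the disconnections

**24 ⇒ 23.** The O–CH3 bond on C4 and the O–CH2OCH3 bond on C4' are the last bonds to be made in the retrosynthetic sense. Free phenols would quench an aryne and the organolithium chemistry, and a free C4–OH beside the prenyl chain invites chroman formation, so both stay masked to the end. The gain is that every earlier intermediate is a neutral ether. The demand is that one Lewis acid removes the acetal and exactly one of three aryl methyl ethers while sparing the olefin. The C4 ether is the one that is flanked on both sides and peri to the formyl oxygen.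

**23 ⇒ 22 ⇒ 21.** No skeletal bond is cut; the formyl carbon is traced back through the primary alcohol to a methyl ester. The reason is that C3 must enter as part of a 1,3-dicarbonyl unit that can carry an iodonium ylide, which an ester allows and a free aldehyde does not. The demand is a reduction and a re-oxidation that leave the acetal, the ethers and the olefin alone.

**21 ⇒ 13 + 18 (through 19 and 20).** The cut is O1–C7a and C3–C3a, the two bonds that tie the furan to ring A. This splits the molecule into two benzene-derived halves of similar size. Ring A arrives with all four substituents in place, and the furan, ring B and the C3 carbon are installed in one operation. The demand is that 19 takes oxygen at C7a and carbon at C3a, and that 18 reacts through its ketone-derived oxygen and not through carbon or the ester oxygen.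

**13 ⇒ 12 ⇒ 11 ⇒ 7 ⇒ 6.** The O–S bond of the triflate and the aryl C–Si bond are cut, and the oxygen is traced back to a carbamate that directs metalation. Because 6 is symmetric, its two ortho positions are identical, so only one silylation product and one aryne are possible. The demand is that metalation occurs ortho to the carbamate without touching the benzylic-allylic CH2 of the prenyl chain.

**6 ⇒ 5 ⇒ 2 + 3 (through 4) ⇒ 1.** The aryl–CH2 bond of the prenyl group (C5–CH2 of the target) and the O–Si bond are cut. The carbon between the two methoxy groups is the most acidic ring position once the phenol is a bulky silyl ether. The gain is two commercial materials, 1 and 3. The demand is metalation only between the methoxy groups and allylation at the primary carbon of 3.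

**18 ⇒ 16 + 17; 16 ⇒ 15 ⇒ 14.** The C–I bond of the ylide, the bond between the ketone α-carbon and the ester carbon, and the O–CH2OCH3 bond are cut in turn. This leads to the commercial compounds 14 and 17 by three routine operations. The demand is only that the ylide is made cold and used soon.

## Other disconnections considered

**Alternative 1:** Ring A is built last on a finished furan. The cut removes C3a–C4, C4–C5 and C6–C7 and leads to the furyl diazoketone A1 and the ynol ether A2.
- Forward key step: irradiation of A1 causes a Wolff rearrangement. The ketene function adds across the triple bond of A2, the four-membered ring opens, a six-electron closure engages the furan β-carbon (C3a), and tautomerisation gives the phenol A3.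
- In its favour: the polarity of A2 fixes the ring A pattern, and A3 has C4–OH free and distinct from C6–OMe with the prenyl chain already on C5. No late selective demethylation is needed, and on this point the alternative is better than the chosen plan.
- Against it: A1 is a tetrasubstituted furan carrying a diazoketone and needs its own multi-step synthesis. A2 is a sensitive skipped enyne. The ketene can also add to the prenyl olefin. The closure must temporarily break furan aromaticity.
- Comparison: on structure both plans set the ring A pattern by one polarising oxygen substituent. On mechanism a pericyclic cascade replaces a polar aryne addition, with comparable regiochemical certainty. The ester-to-aldehyde adjustment is the same in both (equal). On step economy the alternative should be longer, because neither A1 nor A2 is close to commercial material and the free C4 phenol of A3 needs protection or extra reagent during the redox steps.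

**Alternative 2:** The cut is C2–C1' and C3–CHO on a preformed benzofuran A4, with ring B supplied as the pinacol boronate A5.
- Forward key step: A4 is lithiated at C2 (n-BuLi) and added to A5. The chloroiminium electrophile from DMF attacks C3 of the resulting boron ate species and ring B shifts from boron to C2. NaBO3 oxidation and mild acid then restore the furan and release the aldehyde A6, which is identical in structure with 23.
- In its favour: the aldehyde appears at the correct oxidation level, so the two redox steps 11 and 12 are saved. On step economy after the key step the alternative is better. Convergence is equal.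
- Against it: A4 still needs a furan-forming synthesis from 6. The electrophile must attack C3 next to the C4 methoxy group while the electron-rich C7 position competes. A chloroiminium ion as the trigger for such a 1,2-shift has no close analogy.
- Comparison: the chosen annulation belongs to an established reaction class, so on mechanism the chosen plan is safer. On structure the final selective C4 demethylation is the same in both (equal).

**Alternative 3:** The cut is O1–C2 and the bond from C3 to its exocyclic carbon, leading to the diarylalkyne A7.
- Forward key step: PtCl2 activates the alkyne, one acetal oxygen adds to the alkyne carbon bearing ring B, and the methoxymethyl group shifts to C3 to give A8.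
- In its favour: the step is catalytic and atom-economic, and the platinum-catalysed carboalkoxylation of ortho-alkynylphenyl acetals is an established reaction type, so on precedent it is the equal of the chosen plan. Ring A of A7 is symmetric, so either acetal oxygen gives the same product. In A8 the C4 oxygen is an acetal and not a methyl ether, so the final deprotection needs no selective demethylation, which is better than the chosen plan.
- Against it: A8 lacks the C5 prenyl group. It would have to be introduced late by metalation between the C4 and C6 oxygens, in competition with C7, which is flanked by O1 and the C6 methoxy group. The CH2OMe group must then be oxidised to CHO in the presence of electron-rich rings and, later, the prenyl olefin.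
- Comparison: on structure the chosen plan places the prenyl group first on a symmetric arene, where its position is unambiguous, and pays with a selective demethylation; the alternative does the reverse. On step economy the two are expected to be similar, but the unresolved regiochemistry of the late prenylation makes the alternative less secure.

Key step: step 10

Remark: positions are numbered as in benzofuran (O1, C2, C3, C3a, C4–C7, C7a; ring B carbons primed); it is assumed that the ketone-derived oxygen of the ylide is its nucleophilic site, as in other reactions of 1,3-dicarbonyl iodonium ylides with electrophiles.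

## Route

Step 1
Reactants: 1 3,5-dimethoxyphenol
Product: 2 (3,5-dimethoxyphenoxy)tri(propan-2-yl)silane
Conditions: TIPSCl, imidazole, DMF, rt
Reagents that add atoms: triisopropylsilyl chloride, CC(C)[Si](Cl)(C(C)C)C(C)C
Why: Imidazole-promoted O-silylation; the bulky TIPS ether withstands n-BuLi, is a poor directing group and shields its own ortho positions, so the next metalation can only go between the methoxy groups.

Step 2
Reactants: 2 (3,5-dimethoxyphenoxy)tri(propan-2-yl)silane; 3 prenyl bromide (1-bromo-3-methylbut-2-ene)
Product: 5 [3,5-dimethoxy-4-(3-methylbut-2-enyl)phenoxy]tri(propan-2-yl)silane, via aryllithium 4 (not isolated)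
Conditions: n-BuLi, THF, 0 °C to rt; CuBr·SMe2 (10 mol %), prenyl bromide, −78 °C to rt
Reagents that add atoms: none
Why: Directed ortho-metalation at the ring carbon flanked by both methoxy groups gives 4, and copper-catalysed SN2 allylation at the primary carbon of 3 should give the linear prenyl arene; the symmetry of the ring is kept.

Step 3
Reactants: 5 [3,5-dimethoxy-4-(3-methylbut-2-enyl)phenoxy]tri(propan-2-yl)silane
Product: 6 3,5-dimethoxy-4-(3-methylbut-2-enyl)phenol
Conditions: TBAF, THF, 0 °C
Reagents that add atoms: none
Why: Fluoride cleavage of the aryl silyl ether, driven by the Si–F bond, under conditions that leave the prenyl olefin untouched.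

Step 4
Reactants: 6 3,5-dimethoxy-4-(3-methylbut-2-enyl)phenol
Product: 7 3,5-dimethoxy-4-(3-methylbut-2-enyl)phenyl N-(propan-2-yl)carbamate
Conditions: i-PrNCO, Et3N (cat.), CH2Cl2, rt
Reagents that add atoms: isopropyl isocyanate, CC(C)N=C=O
Why: Base-catalysed addition of the phenol to the isocyanate gives the N-isopropyl carbamate, a strong ortho-directing group that can later be removed by mild base.

Step 5
Reactants: 7 3,5-dimethoxy-4-(3-methylbut-2-enyl)phenyl N-(propan-2-yl)carbamate
Product: 11 3,5-dimethoxy-4-(3-methylbut-2-enyl)-2-(trimethylsilyl)phenyl N-(propan-2-yl)carbamate, via N-silyl carbamate 8 (not isolated), via ortho-lithiated N-silyl carbamate 9 (not isolated), via C,N-bis-silyl carbamate 10 (not isolated)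
Conditions: TMSOTf, TMEDA, Et2O, 0 °C to rt; n-BuLi, TMEDA, −78 °C; TMSCl, −78 °C to rt; aq. NH4Cl
Reagents that add atoms: chlorotrimethylsilane, C[Si](C)(C)Cl (the transient N-silyl group of 8 to 10 comes from trimethylsilyl triflate, C[Si](C)(C)OS(=O)(=O)C(F)(F)F, and is lost on work-up)
Why: Directed ortho-metalation: in situ N-silylation (8) removes the acidic N–H, n-BuLi/TMEDA lithiates the position between carbamate and methoxy group (9, both ortho positions being equivalent), TMSCl traps it (10) and the labile N–Si bond is hydrolysed on mild work-up. Low temperature suppresses the anionic ortho-Fries shift and deprotonation of the prenyl CH2, and the near-neutral work-up avoids protodesilylation of the electron-rich arylsilane.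

Step 6
Reactants: 11 3,5-dimethoxy-4-(3-methylbut-2-enyl)-2-(trimethylsilyl)phenyl N-(propan-2-yl)carbamate
Product: 13 3,5-dimethoxy-4-(3-methylbut-2-enyl)-2-(trimethylsilyl)phenyl trifluoromethanesulfonate, via 2-silylphenol 12 (not isolated)
Conditions: DBU, Et2NH, MeCN, 40 °C; then PhNTf2, rt
Reagents that add atoms: N-phenylbis(trifluoromethanesulfonimide), O=S(=O)(N(c1ccccc1)S(=O)(=O)C(F)(F)F)C(F)(F)F
Why: DBU induces E1cB loss of isopropyl isocyanate from the N–H carbamate (trapped by Et2NH), and the hindered phenoxide of 12 is triflated in the same flask by the mild reagent PhNTf2, a standard one-pot route to 2-silylaryl triflates.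

Step 7
Reactants: 14 1-(4-hydroxy-2-methoxyphenyl)ethanone
Product: 15 1-[2-methoxy-4-(methoxymethoxy)phenyl]ethanone
Conditions: MOMCl, i-Pr2NEt, CH2Cl2, 0 °C to rt
Reagents that add atoms: chloromethyl methyl ether, COCCl
Why: O-alkylation of the phenol; the MOM acetal is inert to NaH, KOH, fluoride, hydride and MnO2 and leaves in the final Lewis-acid step together with the C4 methyl group.

Step 8
Reactants: 15 1-[2-methoxy-4-(methoxymethoxy)phenyl]ethanone
Product: 16 methyl 3-[2-methoxy-4-(methoxymethoxy)phenyl]-3-oxopropanoate
Conditions: NaH, (MeO)2CO, THF, reflux; then AcOH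
Reagents that add atoms: dimethyl carbonate, COC(=O)OC
Why: Crossed Claisen condensation of the methyl ketone enolate with dimethyl carbonate, driven by deprotonation of the β-keto ester formed; the methyl ester matches the methanol used in the next step.

Step 9
Reactants: 16 methyl 3-[2-methoxy-4-(methoxymethoxy)phenyl]-3-oxopropanoate; 17 (diacetoxyiodo)benzene
Product: 18 phenyliodonium ylide of methyl 3-[2-methoxy-4-(methoxymethoxy)phenyl]-3-oxopropanoate
Conditions: KOH, MeOH, −10 to 0 °C; ice-water, filtration
Reagents that add atoms: none
Why: Ligand exchange of the potassium enolate at trivalent iodine with loss of both acetates gives the stabilised ylide, the standard preparation of 1,3-dicarbonyl phenyliodonium ylides; 18 is kept cold and used without delay.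

Step 10
Reactants: 13 3,5-dimethoxy-4-(3-methylbut-2-enyl)-2-(trimethylsilyl)phenyl trifluoromethanesulfonate; 18 phenyliodonium ylide of methyl 3-[2-methoxy-4-(methoxymethoxy)phenyl]-3-oxopropanoate
Product: 21 methyl 4,6-dimethoxy-2-[2-methoxy-4-(methoxymethoxy)phenyl]-5-(3-methylbut-2-enyl)benzofuran-3-carboxylate, via aryne 19 (not isolated), via zwitterion 20 (not isolated)
Conditions: CsF (3 equiv), 18 (1.5 equiv), MeCN, 0 °C to rt
Reagents that add atoms: none
Why: Fluoride attacks silicon of 13 and triflate departs, releasing aryne 19 slowly. Ylide 18 is an enolate whose carbon is blocked by trivalent iodine, so it reacts through oxygen, and the ketone-derived oxygen, conjugated with the electron-rich ring B, is more nucleophilic than the ester oxygen. This oxygen adds to C7a, the aryne carbon remote from the flanking C4 methoxy group, because the inductive pull of that C–O bond and the distortion it imposes on the aryne place the developing carbanion at C3a; C7a is also the less hindered terminus. In zwitterion 20 the C3a carbanion then bonds to the iodonium-bearing carbon with expulsion of iodobenzene, either by in-plane vinylic substitution or by ligand coupling at iodine. The furan is thus closed as a five-membered ring in a formal (3+2) annulation (O1–C7a first, C3–C3a second), the breaking C–I bond lying outside the new ring, and it is aromatic as formed, so no oxidation is needed. The closest known reaction type is the fluoride-mediated annulation of arynes from 2-silylaryl triflates with phenyliodonium ylides of 1,3-dicarbonyl compounds to give benzofurans, and this step is that reaction applied to a tetrasubstituted aryne and an aryl β-keto ester ylide. No stereocentre is formed. The selectivity needed is regiochemical (oxygen at C7a, carbon at C3a) and is secured by the single oxygen substituent flanking the aryne, while the symmetry of 6 guarantees that only aryne 19 can form.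

Step 11
Reactants: 21 methyl 4,6-dimethoxy-2-[2-methoxy-4-(methoxymethoxy)phenyl]-5-(3-methylbut-2-enyl)benzofuran-3-carboxylate
Product: 22 [4,6-dimethoxy-2-[2-methoxy-4-(methoxymethoxy)phenyl]-5-(3-methylbut-2-enyl)benzofuran-3-yl]methanol
Conditions: i-Bu2AlH (3 equiv), CH2Cl2, −78 to 0 °C; aq. potassium sodium tartrate
Reagents that add atoms: none
Why: Hydride reduction of the ester to the primary alcohol; ethers, the acetal and the isolated olefin are not reduced, and the buffered tartrate work-up protects the acid-labile, electron-rich benzofuranylmethanol.

Step 12
Reactants: 22 [4,6-dimethoxy-2-[2-methoxy-4-(methoxymethoxy)phenyl]-5-(3-methylbut-2-enyl)benzofuran-3-yl]methanol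
Product: 23 4,6-dimethoxy-2-[2-methoxy-4-(methoxymethoxy)phenyl]-5-(3-methylbut-2-enyl)benzofuran-3-carbaldehyde
Conditions: MnO2, CH2Cl2, rt
Reagents that add atoms: none
Why: MnO2 oxidises the benzylic-type heteroarylmethanol selectively to the aldehyde under neutral heterogeneous conditions, without over-oxidation and without attack on the prenyl group.

Step 13
Reactants: 23 4,6-dimethoxy-2-[2-methoxy-4-(methoxymethoxy)phenyl]-5-(3-methylbut-2-enyl)benzofuran-3-carbaldehyde
Product: 24 ebenfuran IV, 4-hydroxy-2-(4-hydroxy-2-methoxyphenyl)-6-methoxy-5-(3-methylbut-2-enyl)benzofuran-3-carbaldehyde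
Conditions: BCl3, CH2Cl2, −78 to −20 °C; cold aq. NaHCO3
Reagents that add atoms: none
Why: Lewis-acid ether cleavage: boron bound to the formyl oxygen is delivered to the peri C4 methoxy group, which is also the only methyl ether twisted out of conjugation by two flanking substituents and hence the most basic, and chloride removes its methyl group. The MOM acetal is cleaved by BCl3 much faster than any aryl methyl ether, while the in-plane C6 and C2' methyl ethers and the olefin should survive at low temperature with a basic quench.

## Compound list

1 | 3,5-dimethoxyphenol | COc1cc(O)cc(OC)c1 | starting material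
2 | (3,5-dimethoxyphenoxy)tri(propan-2-yl)silane | COc1cc(O[Si](C(C)C)(C(C)C)C(C)C)cc(OC)c1 | intermediate
3 | prenyl bromide (1-bromo-3-methylbut-2-ene) | CC(C)=CCBr | starting material
4 | [2,6-dimethoxy-4-(triisopropylsilyloxy)phenyl]lithium | [Li]c1c(OC)cc(O[Si](C(C)C)(C(C)C)C(C)C)cc1OC | intermediate
5 | [3,5-dimethoxy-4-(3-methylbut-2-enyl)phenoxy]tri(propan-2-yl)silane | COc1cc(O[Si](C(C)C)(C(C)C)C(C)C)cc(OC)c1CC=C(C)C | intermediate
6 | 3,5-dimethoxy-4-(3-methylbut-2-enyl)phenol | COc1cc(O)cc(OC)c1CC=C(C)C | intermediate
7 | 3,5-dimethoxy-4-(3-methylbut-2-enyl)phenyl N-(propan-2-yl)carbamate | COc1cc(OC(=O)NC(C)C)cc(OC)c1CC=C(C)C | intermediate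
8 | 3,5-dimethoxy-4-(3-methylbut-2-enyl)phenyl N-(propan-2-yl)-N-(trimethylsilyl)carbamate | COc1cc(OC(=O)N(C(C)C)[Si](C)(C)C)cc(OC)c1CC=C(C)C | intermediate
9 | [2,4-dimethoxy-3-(3-methylbut-2-enyl)-6-{[propan-2-yl(trimethylsilyl)carbamoyl]oxy}phenyl]lithium | COc1cc(OC(=O)N(C(C)C)[Si](C)(C)C)c([Li])c(OC)c1CC=C(C)C | intermediate
10 | 3,5-dimethoxy-4-(3-methylbut-2-enyl)-2-(trimethylsilyl)phenyl N-(propan-2-yl)-N-(trimethylsilyl)carbamate | COc1cc(OC(=O)N(C(C)C)[Si](C)(C)C)c([Si](C)(C)C)c(OC)c1CC=C(C)C | intermediate
11 | 3,5-dimethoxy-4-(3-methylbut-2-enyl)-2-(trimethylsilyl)phenyl N-(propan-2-yl)carbamate | COc1cc(OC(=O)NC(C)C)c([Si](C)(C)C)c(OC)c1CC=C(C)C | intermediate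
12 | 3,5-dimethoxy-4-(3-methylbut-2-enyl)-2-(trimethylsilyl)phenol | COc1cc(O)c([Si](C)(C)C)c(OC)c1CC=C(C)C | intermediate
13 | 3,5-dimethoxy-4-(3-methylbut-2-enyl)-2-(trimethylsilyl)phenyl trifluoromethanesulfonate | COc1cc(OS(=O)(=O)C(F)(F)F)c([Si](C)(C)C)c(OC)c1CC=C(C)C | intermediate
14 | 1-(4-hydroxy-2-methoxyphenyl)ethanone | CC(=O)c1ccc(O)cc1OC | starting material
15 | 1-[2-methoxy-4-(methoxymethoxy)phenyl]ethanone | CC(=O)c1ccc(OCOC)cc1OC | intermediate
16 | methyl 3-[2-methoxy-4-(methoxymethoxy)phenyl]-3-oxopropanoate | COC(=O)CC(=O)c1ccc(OCOC)cc1OC | intermediate
17 | (diacetoxyiodo)benzene | CC(=O)OI(OC(C)=O)c1ccccc1 | starting material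
18 | phenyliodonium ylide of methyl 3-[2-methoxy-4-(methoxymethoxy)phenyl]-3-oxopropanoate (iodine on C2) | COC(=O)[C-]([I+]c1ccccc1)C(=O)c1ccc(OCOC)cc1OC | intermediate
19 | 3,5-dimethoxy-4-(3-methylbut-2-enyl)benzyne (1,2-didehydro-3,5-dimethoxy-4-(3-methylbut-2-enyl)benzene) | COC1=CC#CC(OC)=C1CC=C(C)C | intermediate
20 | zwitterion from O-addition of 18 to 19: 3,5-dimethoxy-4-(3-methylbut-2-enyl)phenyl-2-ide 3-methoxy-1-[2-methoxy-4-(methoxymethoxy)phenyl]-3-oxo-2-(phenyliodonio)prop-1-enyl ether (alkene geometry not fixed) | COC(=O)C([I+]c1ccccc1)=C(Oc1cc(OC)c(CC=C(C)C)c(OC)[c-]1)c1ccc(OCOC)cc1OC | intermediate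
21 | methyl 4,6-dimethoxy-2-[2-methoxy-4-(methoxymethoxy)phenyl]-5-(3-methylbut-2-enyl)benzofuran-3-carboxylate | COC(=O)c1c(-c2ccc(OCOC)cc2OC)oc2cc(OC)c(CC=C(C)C)c(OC)c12 | intermediate
22 | [4,6-dimethoxy-2-[2-methoxy-4-(methoxymethoxy)phenyl]-5-(3-methylbut-2-enyl)benzofuran-3-yl]methanol | COCOc1ccc(-c2oc3cc(OC)c(CC=C(C)C)c(OC)c3c2CO)c(OC)c1 | intermediate
23 | 4,6-dimethoxy-2-[2-methoxy-4-(methoxymethoxy)phenyl]-5-(3-methylbut-2-enyl)benzofuran-3-carbaldehyde | COCOc1ccc(-c2oc3cc(OC)c(CC=C(C)C)c(OC)c3c2C=O)c(OC)c1 | intermediate
24 | ebenfuran IV, 4-hydroxy-2-(4-hydroxy-2-methoxyphenyl)-6-methoxy-5-(3-methylbut-2-enyl)benzofuran-3-carbaldehyde | COc1cc(O)ccc1-c1oc2cc(OC)c(CC=C(C)C)c(O)c2c1C=O | target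

## Step count and least certain steps

Total step count: 13. Longest linear sequence: 10 steps (steps 1 to 6, then 10 to 13, from 1); the ring B branch is 3 steps (7 to 9) and joins at step 10.

**Step 10 (key step).**
- Most likely to go wrong: addition in the wrong sense or through the wrong atom (carbon-first or ester-oxygen attack of 18 on 19), either of which would relocate the substituents around the furan; and thermal loss of iodobenzene from 18 before 19 is released.
- Fallback: oxidative annulation of 6 with 16 under FeCl3·6H2O (cat.), (t-BuO)2, ClCH2CH2Cl, heat. The ortho C–H of the phenol (both ortho positions of 6 are equivalent) is coupled to the α-carbon of the β-keto ester and the phenol oxygen then condenses with the ketone. It sets out from 6 and 16 and returns to the route at 21 (F0: no new compound). Its price is a hot, oxidising, Lewis-acidic medium that puts the prenyl group and the MOM acetal at some risk, which is why it is the reserve.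

**Step 13.**
- Most likely to go wrong: acid-induced addition of the freshly liberated C4 phenol, or of HCl, across the prenyl double bond during reaction or quench; and incomplete discrimination between the C4 and C6 methyl ethers.
- Fallback: from 23 the deprotection is split into two mechanistically different operations. Dilute HCl in MeOH at rt first hydrolyses only the MOM acetal, while the C4 oxygen is still methylated and cannot cyclise onto the olefin, giving 2-(4-hydroxy-2-methoxyphenyl)-4,6-dimethoxy-5-(3-methylbut-2-enyl)benzofuran-3-carbaldehyde F1. MgI2·OEt2 in warm toluene/THF then bridges the formyl oxygen and the C4 ether oxygen, and iodide removes the methyl group under non-protic conditions, returning at 24.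

**Step 9.**
- Most likely to go wrong: decomposition of the acyclic ylide on isolation or storage (loss of iodobenzene, solvolysis) and poor solubility in MeCN.
- Fallback: from 16, with 2-MeOC6H4I(OAc)2 in place of 17 under the same base, the (2-methoxyphenyl)iodonium ylide of methyl 3-[2-methoxy-4-(methoxymethoxy)phenyl]-3-oxopropanoate F2 would be prepared. Its ortho methoxy group coordinates iodine intramolecularly, and such ylides are more soluble and longer lived. F2 would replace 18 in step 10 and the route is rejoined at 21.

**Step 5.**
- Most likely to go wrong: competing deprotonation of the benzylic-allylic CH2 of the prenyl chain, anionic ortho-Fries migration of the carbamoyl group on warming, or protodesilylation of the electron-rich arylsilane on work-up.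
- Fallback: from 6 by the halogen-based route to 2-silylaryl triflates. NBS (1 equiv, CH2Cl2, −78 °C; the trioxygenated ring is expected to out-compete the olefin) gives 2-bromo-3,5-dimethoxy-4-(3-methylbut-2-enyl)phenol F3. (Me3Si)2NH in THF at reflux gives [2-bromo-3,5-dimethoxy-4-(3-methylbut-2-enyl)phenoxy]trimethylsilane F4. n-BuLi in THF at −100 °C (bromine–lithium exchange and 1,3 O-to-C silyl shift, a retro-Brook rearrangement) gives the lithium salt of 12, which is triflated in the same flask with Tf2O to rejoin the route at 13.

**Step 11.**
- Most likely to go wrong: ionisation of the very electron-rich benzofuran-3-ylmethanol, leading to over-reduction to the 3-methyl compound or to ether and dimer formation; and sluggish reduction of the hindered, vinylogous-carbonate-like ester.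
- Fallback: from 21, aminolysis with MeNH(OMe)·HCl and i-PrMgCl (THF, −20 °C) gives N-methoxy-N-methyl-4,6-dimethoxy-2-[2-methoxy-4-(methoxymethoxy)phenyl]-5-(3-methylbut-2-enyl)benzofuran-3-carboxamide F5. i-Bu2AlH (THF, −78 °C) then gives a chelated tetrahedral intermediate that holds the aldehyde oxidation level until work-up, so the route is rejoined directly at 23 and 22 and the MnO2 step are bypassed.

## Further compounds

F0 | step 10 | none | none
F1 | step 13 | 2-(4-hydroxy-2-methoxyphenyl)-4,6-dimethoxy-5-(3-methylbut-2-enyl)benzofuran-3-carbaldehyde | COc1cc(O)ccc1-c1oc2cc(OC)c(CC=C(C)C)c(OC)c2c1C=O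
F2 | step 9 | (2-methoxyphenyl)iodonium ylide of methyl 3-[2-methoxy-4-(methoxymethoxy)phenyl]-3-oxopropanoate | COC(=O)[C-]([I+]c1ccccc1OC)C(=O)c1ccc(OCOC)cc1OC
F3 | step 5 | 2-bromo-3,5-dimethoxy-4-(3-methylbut-2-enyl)phenol | COc1cc(O)c(Br)c(OC)c1CC=C(C)C
F4 | step 5 | [2-bromo-3,5-dimethoxy-4-(3-methylbut-2-enyl)phenoxy]trimethylsilane | COc1cc(O[Si](C)(C)C)c(Br)c(OC)c1CC=C(C)C
F5 | step 11 | N-methoxy-N-methyl-4,6-dimethoxy-2-[2-methoxy-4-(methoxymethoxy)phenyl]-5-(3-methylbut-2-enyl)benzofuran-3-carboxamide | CON(C)C(=O)c1c(-c2ccc(OCOC)cc2OC)oc2cc(OC)c(CC=C(C)C)c(OC)c12
A1 | alternative 1 | methyl 5-(2-diazoacetyl)-2-[2-methoxy-4-(triisopropylsilyloxy)phenyl]furan-3-carboxylate | COC(=O)c1cc(C(=O)C=[N+]=[N-])oc1-c1ccc(O[Si](C(C)C)(C(C)C)C(C)C)cc1OC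
A2 | alternative 1 | 1-methoxy-5-methylhex-4-en-1-yne | COC#CCC=C(C)C
A3 | alternative 1 | methyl 4-hydroxy-6-methoxy-2-[2-methoxy-4-(triisopropylsilyloxy)phenyl]-5-(3-methylbut-2-enyl)benzofuran-3-carboxylate | COC(=O)c1c(-c2ccc(O[Si](C(C)C)(C(C)C)C(C)C)cc2OC)oc2cc(OC)c(CC=C(C)C)c(O)c12
A4 | alternative 2 | 4,6-dimethoxy-5-(3-methylbut-2-enyl)benzofuran | COc1cc2occc2c(OC)c1CC=C(C)C
A5 | alternative 2 | 2-[2-methoxy-4-(methoxymethoxy)phenyl]-4,4,5,5-tetramethyl-1,3,2-dioxaborolane | COCOc1ccc(B2OC(C)(C)C(C)(C)O2)c(OC)c1
A6 | alternative 2 | 4,6-dimethoxy-2-[2-methoxy-4-(methoxymethoxy)phenyl]-5-(3-methylbut-2-enyl)benzofuran-3-carbaldehyde | COCOc1ccc(-c2oc3cc(OC)c(CC=C(C)C)c(OC)c3c2C=O)c(OC)c1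
A7 | alternative 3 | 1-{[2,6-bis(methoxymethoxy)-4-methoxyphenyl]ethynyl}-2-methoxy-4-(triisopropylsilyloxy)benzene | COCOc1cc(OC)cc(OCOC)c1C#Cc1ccc(O[Si](C(C)C)(C(C)C)C(C)C)cc1OC
A8 | alternative 3 | 6-methoxy-3-(methoxymethyl)-4-(methoxymethoxy)-2-[2-methoxy-4-(triisopropylsilyloxy)phenyl]benzofuran | COCc1c(-c2ccc(O[Si](C(C)C)(C(C)C)C(C)C)cc2OC)oc2cc(OC)cc(OCOC)c12
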